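The runs come from a simulation for an exercise, and the scatter is random.

If target feeds its own making and is lost by a first-order step, the height of its crest can be reckoned from one concentration and the charge instead of being read off a curve.

| setting | Monday's | Sunday's | flask |
|---|---|---|---|
| substrate | 0.74 M | 1.7 M | 1.1 M |
| remark | run made earlier | run made earlier |  |
| time |  |  | 2.5 min |

- Monday's (time / s: target / %, substrate / %): 12.0: 3, 100; 20.0: 0, 99; 30.0: 3, 98; 50.0: 35, 54; 90.0: 34, 1
- Sunday's (time / s: target / %, substrate / %): 12.0: 0, 98; 20.0: 25, 75; 30.0: 74, 7; 50.0: 45, 1; 90.0: 20, 0

(readings scatter by 1.5 percentage points)



1. time, not beyond 2.5 min, at which the flask holds most target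
2. the amount of target, in percent of the substrate charged, at that time

Minutes. The first speaker noted that substrate sits, then collapses, the mark of autocatalysis, and that in Sunday's run ln(target/substrate) climbed at a = 0.346 /s. The second reported that target in Sunday's run then fell at k = 0.0249 /s.

The chair proposed balance as the zero of the scale. Making per target, the chair argued, goes with substrate concentration and losing doesn't, so the crest should lie at the crest concentration κ, the substrate concentration where the two are equal: κ = k·c/a with Sunday's charge c, or 0.122 M as read from these readings.

For the flask, the members reckoned the substrate left at the crest, as a share of the charge, as s = 11.1%. The loss summed along the rise, as a share of the charge, is s·ln(1/s), which puts the crest at 64.5%. Scaling Sunday's time of equal substrate and target by the charges gives 35.8 s in the flask, and the members put the crest at 0.752 min.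

The forecast, which reasoned that “Formation speeds up with concentration while loss does not”, gave 0.72 min and 62%, slightly different figures.

The flask gives 0.737 min and 65.6%.

    substrate + target → 2 target (k = 0.250 /M/s)
    substrate → target (k = 4.90 × 10⁻⁵ /s)
    target ⇌ isomer of the product (K = 8.70, k = 0.0300 /s)

At that time the flask holds 0.115 M of substrate, beside κ of 0.122 M. The loss is the passing of target into isomer of the product: without it the flask's highest target is 100%, not 65.6%. With 0.44 M charged, κ predicts a crest of 36.7%, and that neighbour flask reaches 39.8%.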